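**Retrosynthetic overview**

1. The last C–C bond is C1–aryl: guaiacol captures the C1 benzylic cation of a 1-tetralol by Friedel–Crafts alkylation (para to OH, trans to C2); the benzyl ethers then come off by hydrogenolysis.
2. The tetralin carbocycle (C1–C4, C4a, C8a) is traced to a 4-phenylsulfonyl-1-tetralone, cut at C4–C4a and C1–C8a into a C4a≡C8a aryne and a 2-sulfonylcyclobutanone that holds C1–C4.
3. Feature used: the methoxy group on C8, next to ring-fusion carbon C8a, polarises the aryne so that carbon C4 adds at C4a and the acyl carbon C1 ends on C8a; C2 and C3 with their trans CH2OR groups are adjacent carbons of the four-membered ring.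
4. The (2R,3R)-cyclobutanone comes from an auxiliary-controlled [2+2] of di-(+)-menthyl fumarate with ketene dimethyl acetal; the aryne precursor comes from O-benzylsyringaldehyde through a symmetric phenol.
5. Ring order: cyclobutane (step 2), then its two-carbon expansion to the benzo-fused six-membered ring (step 11); both benzene rings are bought.

Key step: step 11

Assumption: in the aluminium-promoted [2+2] of dimenthyl fumarate with a ketene acetal, the (−)-menthyl ester is taken to lead to the (1S,2R) diester; the (+)-menthyl ester is therefore used to reach the (1R,2S) diester needed for C2 and C3.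

Remark: silyl triflate 17 carries the silyl group between OTf and OMe. Either placement of the two leaving groups gives the same aryne, and this one is reached from a symmetric phenol with no regiochemical question.

**Route**

Step 1
Reactants: 1 fumaryl chloride; 2 (1S,2R,5S)-(+)-menthol
Product: 3 di-(+)-menthyl fumarate
Conditions: 2 (2.1 equiv), toluene, 90 °C, N2 sweep
Reagents that add atoms: none
Why: Esterification of a secondary alcohol by an acyl chloride, which leaves the E alkene and the menthyl stereocentres untouched.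

Step 2
Reactants: 3 di-(+)-menthyl fumarate; 4 1,1-dimethoxyethene
Product: 5 di-(+)-menthyl (1R,2S)-3,3-dimethoxycyclobutane-1,2-dicarboxylate
Conditions: iBu2AlCl (2 equiv), toluene–hexane, −78 °C
Reagents that add atoms: none
Why: Lewis-acid-promoted stepwise [2+2] cycloaddition of a ketene acetal to a fumarate; the trans relation of the two ester carbons comes from the E alkene, and their absolute configuration from the menthyl esters, which should shield one face of the aluminium-bound fumarate.

Step 3
Reactants: 5 di-(+)-menthyl (1R,2S)-3,3-dimethoxycyclobutane-1,2-dicarboxylate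
Product: 6 [(1R,2R)-3,3-dimethoxycyclobutane-1,2-diyl]dimethanol
Conditions: LiAlH4, THF, 0 °C → rt
Reagents that add atoms: none
Why: Hydride reduction of both esters to primary alcohols; the ketal is inert and the stereocentres are not involved (the descriptor at the ketal-adjacent carbon changes only by CIP priority).

Step 4
Reactants: 6 [(1R,2R)-3,3-dimethoxycyclobutane-1,2-diyl]dimethanol
Product: 7 (2R,3R)-2,3-bis[(benzyloxy)methyl]-1,1-dimethoxycyclobutane
Conditions: NaH, BnBr, Bu4NI (cat.), THF–DMF, 0 °C → rt
Reagents that add atoms: benzyl bromide, BrCc1ccccc1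
Why: Williamson etherification of two primary alkoxides; the ketal tolerates base.

Step 5
Reactants: 7 (2R,3R)-2,3-bis[(benzyloxy)methyl]-1,1-dimethoxycyclobutane
Product: 8 (2R,3R)-2,3-bis[(benzyloxy)methyl]cyclobutan-1-one
Conditions: 0.5 M aq. H2SO4, MeCN, rt
Reagents that add atoms: water, O
Why: Acid hydrolysis of a dimethyl ketal; benzyl ethers are stable, and any enolisation at C2 can only return the favoured trans isomer.

Step 6
Reactants: 8 (2R,3R)-2,3-bis[(benzyloxy)methyl]cyclobutan-1-one
Product: 9 (2R,3R)-2,3-bis[(benzyloxy)methyl]-4-(phenylsulfanyl)cyclobutan-1-one (C4 epimers)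
Conditions: LiHMDS (2.1 equiv), THF, −78 °C; PhSO2SPh (1.0 equiv), −78 °C
Reagents that add atoms: S-phenyl benzenethiosulfonate, O=S(=O)(Sc1ccccc1)c1ccccc1
Why: α-Sulfenylation of the kinetic lithium enolate; the hindered base should remove a proton from the unsubstituted C4 methylene rather than from the substituted C2, and the second equivalent of base holds the product as its enolate.

Step 7
Reactants: 9 (2R,3R)-2,3-bis[(benzyloxy)methyl]-4-(phenylsulfanyl)cyclobutan-1-one
Product: 10 (2R,3R)-2,3-bis[(benzyloxy)methyl]-4-(phenylsulfonyl)cyclobutan-1-one (C4 epimers)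
Conditions: dimethyldioxirane (2.5 equiv), acetone, −20 → 0 °C
Reagents that add atoms: dimethyldioxirane, CC1(C)OO1
Why: Oxidation of a sulfide to the sulfone by a neutral, non-nucleophilic dioxirane, chosen because a peracid could bring about Baeyer–Villiger oxidation of the strained ketone.

Step 8
Reactants: 11 4-(benzyloxy)-3,5-dimethoxybenzaldehyde
Product: 13 4-(benzyloxy)-3,5-dimethoxyphenol, via aryl formate 12 (not isolated)
Conditions: mCPBA, CH2Cl2, 0 °C → rt; then K2CO3 (cat.), MeOH, rt
Reagents that add atoms: meta-chloroperoxybenzoic acid, O=C(OO)c1cccc(Cl)c1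
Why: Baeyer–Villiger (Dakin-type) oxidation of an electron-rich benzaldehyde with aryl migration, followed by methanolysis of the formate.

Step 9
Reactants: 13 4-(benzyloxy)-3,5-dimethoxyphenol
Product: 14 4-(benzyloxy)-2-bromo-3,5-dimethoxyphenol
Conditions: NBS (1.0 equiv), CH2Cl2, −78 → −20 °C
Reagents that add atoms: N-bromosuccinimide, O=C1CCC(=O)N1Br
Why: Electrophilic aromatic bromination ortho to the phenol; the two free ring positions are equivalent by symmetry, so only one monobromide can form.

Step 10
Reactants: 14 4-(benzyloxy)-2-bromo-3,5-dimethoxyphenol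
Product: 17 4-(benzyloxy)-3,5-dimethoxy-2-(trimethylsilyl)phenyl trifluoromethanesulfonate, via aryl trimethylsilyl ether 15 (not isolated), via lithium 2-silylphenoxide 16 (not isolated)
Conditions: HMDS, THF, 65 °C, then evaporate; n-BuLi, THF, −78 °C; Tf2O, −78 °C → rt
Reagents that add atoms: hexamethyldisilazane, C[Si](C)(C)N[Si](C)(C)C; trifluoromethanesulfonic anhydride, O=S(=O)(OS(=O)(=O)C(F)(F)F)C(F)(F)F
Why: O-Silylation, bromine–lithium exchange, 1,3 O→C silyl shift (retro-Brook rearrangement) and O-triflation of the phenoxide, the standard sequence from ortho-bromophenols to ortho-silyl aryl triflates.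

Step 11
Reactants: 10 (2R,3R)-2,3-bis[(benzyloxy)methyl]-4-(phenylsulfonyl)cyclobutan-1-one; 17 4-(benzyloxy)-3,5-dimethoxy-2-(trimethylsilyl)phenyl trifluoromethanesulfonate
Product: 20 (2R,3R)-7-(benzyloxy)-2,3-bis[(benzyloxy)methyl]-6,8-dimethoxy-4-(phenylsulfonyl)-3,4-dihydronaphthalen-1(2H)-one (C4 epimers), via aryne 18 (not isolated), via fused cyclobutoxide 19 (not isolated)
Conditions: 17 (1.3 equiv), CsF (3 equiv), MeCN, 60 °C
Reagents that add atoms: none
Why: Proposed new method: fluoride attack on silicon in 17 expels triflate to give aryne 18, the caesium enolate of β-keto sulfone 10 adds through C4 to the aryne carbon remote from the methoxy group (C4a), the aryl anion left at C8a adds to the strained C1 carbonyl, and the fused cyclobutoxide 19 opens by retro-aldol cleavage of C1–C4 to a sulfonyl-stabilised benzylic carbanion that is protonated by a further molecule of 10. The closest known reaction type is the aryne acyl-alkylation (C–C σ-bond insertion) that expands cyclic β-keto esters and α-sulfonyl cycloalkanones of ring size five and above by two carbons; a cyclobutanone has not been used, but its ring strain should speed both the carbonyl addition and the fragmentation. The six-membered ring is not closed directly: a 4-exo-trig addition of the aryl anion to C=O gives a benzo-fused bicyclo[2.2.0] alkoxide, and cleavage of the bond shared by its two four-membered rings leaves the tetralone ring. C2 and C3 are carried over from 10 (C2, now α to an aryl ketone, can only equilibrate toward the trans arrangement), and the one new stereocentre, C4, forms by uncontrolled protonation and is removed in step 13. The selectivity needed is addition of the carbon nucleophile at C4a and not at C8a, which the inductive and distortion effect of the methoxy group flanking C8a should secure, together with carbonyl capture by the aryl anion ahead of its protonation, which the electrophilic four-membered ketone held next to it should favour.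

Step 12
Reactants: 20 (2R,3R)-7-(benzyloxy)-2,3-bis[(benzyloxy)methyl]-6,8-dimethoxy-4-(phenylsulfonyl)-3,4-dihydronaphthalen-1(2H)-one
Product: 21 (2R,3R)-7-(benzyloxy)-2,3-bis[(benzyloxy)methyl]-6,8-dimethoxy-4-(phenylsulfonyl)-1,2,3,4-tetrahydronaphthalen-1-ol (C1 and C4 epimers)
Conditions: NaBH4, MeOH–THF, 0 °C → rt
Reagents that add atoms: none
Why: Borohydride reduction of the aryl ketone, done before desulfonylation so that no ketone is exposed to the electron-transfer reagent; the C1 configuration is irrelevant because C1 is ionised in step 14.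

Step 13
Reactants: 21 (2R,3R)-7-(benzyloxy)-2,3-bis[(benzyloxy)methyl]-6,8-dimethoxy-4-(phenylsulfonyl)-1,2,3,4-tetrahydronaphthalen-1-ol
Product: 22 (2R,3R)-7-(benzyloxy)-2,3-bis[(benzyloxy)methyl]-6,8-dimethoxy-1,2,3,4-tetrahydronaphthalen-1-ol (C1 epimers)
Conditions: Mg turnings (excess), MeOH–THF, 50 °C
Reagents that add atoms: none
Why: Reductive desulfonylation of a benzylic phenyl sulfone by single-electron transfer from magnesium in methanol; benzyl ethers, the free alcohol and C3 are not affected.

Step 14
Reactants: 22 (2R,3R)-7-(benzyloxy)-2,3-bis[(benzyloxy)methyl]-6,8-dimethoxy-1,2,3,4-tetrahydronaphthalen-1-ol; 23 guaiacol (2-methoxyphenol)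
Product: 25 (1S,2R,3R)-7-(benzyloxy)-2,3-bis[(benzyloxy)methyl]-1-(4-hydroxy-3-methoxyphenyl)-6,8-dimethoxy-1,2,3,4-tetrahydronaphthalene, via C1 benzylic cation 24 (not isolated)
Conditions: 23 (10 equiv), BF3·OEt2 (1.2 equiv), CH2Cl2, −40 → 0 °C
Reagents that add atoms: none
Why: SN1 Friedel–Crafts alkylation in which the C1 cation, stabilised by the para C6 and ortho C8 methoxy groups, is taken up by guaiacol para to its hydroxyl (strongest donor, least hindered site); the arene should add to the face of C1 opposite the C2 CH2OBn group, giving the 1,2-trans (1S) product, which reversible ionisation would also favour.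

Step 15
Reactants: 25 (1S,2R,3R)-7-(benzyloxy)-2,3-bis[(benzyloxy)methyl]-1-(4-hydroxy-3-methoxyphenyl)-6,8-dimethoxy-1,2,3,4-tetrahydronaphthalene
Product: 26 (+)-8-methoxyisolariciresinol
Conditions: H2 (1 atm), 10% Pd/C, EtOAc–MeOH, rt
Reagents that add atoms: none
Why: Hydrogenolysis of one aryl and two alkyl benzyl ethers; the C1–aryl bond is a C–C bond and is not cleaved, so no stereocentre is touched.

**Compound list**

1 | fumaryl chloride | O=C(Cl)/C=C/C(=O)Cl | starting material
2 | (1S,2R,5S)-(+)-menthol | CC(C)[C@H]1CC[C@H](C)C[C@@H]1O | starting material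
3 | di-(+)-menthyl fumarate, bis[(1S,2R,5S)-5-methyl-2-(propan-2-yl)cyclohexyl] (E)-but-2-enedioate | O=C(/C=C/C(=O)O[C@H]1C[C@@H](C)CC[C@@H]1C(C)C)O[C@H]1C[C@@H](C)CC[C@@H]1C(C)C | intermediate
4 | 1,1-dimethoxyethene (ketene dimethyl acetal) | C=C(OC)OC | starting material
5 | di-(+)-menthyl (1R,2S)-3,3-dimethoxycyclobutane-1,2-dicarboxylate (esters trans) | COC1(OC)[C@@H](C(=O)O[C@H]2C[C@@H](C)CC[C@@H]2C(C)C)[C@H](C(=O)O[C@H]2C[C@@H](C)CC[C@@H]2C(C)C)C1 | intermediate
6 | [(1R,2R)-3,3-dimethoxycyclobutane-1,2-diyl]dimethanol (trans) | COC1(OC)[C@@H](CO)[C@H](CO)C1 | intermediate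
7 | (2R,3R)-2,3-bis[(benzyloxy)methyl]-1,1-dimethoxycyclobutane | COC1(OC)[C@@H](COCc2ccccc2)[C@H](COCc2ccccc2)C1 | intermediate
8 | (2R,3R)-2,3-bis[(benzyloxy)methyl]cyclobutan-1-one (trans) | O=C1[C@@H](COCc2ccccc2)[C@H](COCc2ccccc2)C1 | intermediate
9 | (2R,3R)-2,3-bis[(benzyloxy)methyl]-4-(phenylsulfanyl)cyclobutan-1-one, C4 epimers | O=C1[C@@H](COCc2ccccc2)[C@H](COCc2ccccc2)C1Sc1ccccc1 | intermediate
10 | (2R,3R)-2,3-bis[(benzyloxy)methyl]-4-(phenylsulfonyl)cyclobutan-1-one, C4 epimers | O=C1[C@@H](COCc2ccccc2)[C@H](COCc2ccccc2)C1S(=O)(=O)c1ccccc1 | intermediate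
11 | 4-(benzyloxy)-3,5-dimethoxybenzaldehyde | COc1cc(C=O)cc(OC)c1OCc1ccccc1 | starting material
12 | 4-(benzyloxy)-3,5-dimethoxyphenyl formate | COc1cc(OC=O)cc(OC)c1OCc1ccccc1 | intermediate
13 | 4-(benzyloxy)-3,5-dimethoxyphenol | COc1cc(O)cc(OC)c1OCc1ccccc1 | intermediate
14 | 4-(benzyloxy)-2-bromo-3,5-dimethoxyphenol | COc1cc(O)c(Br)c(OC)c1OCc1ccccc1 | intermediate
15 | [4-(benzyloxy)-2-bromo-3,5-dimethoxyphenoxy]trimethylsilane | COc1cc(O[Si](C)(C)C)c(Br)c(OC)c1OCc1ccccc1 | intermediate
16 | lithium 4-(benzyloxy)-3,5-dimethoxy-2-(trimethylsilyl)phenoxide | [Li+].[O-]c1cc(OC)c(OCc2ccccc2)c(OC)c1[Si](C)(C)C | intermediate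
17 | 4-(benzyloxy)-3,5-dimethoxy-2-(trimethylsilyl)phenyl trifluoromethanesulfonate | COc1cc(OS(=O)(=O)C(F)(F)F)c([Si](C)(C)C)c(OC)c1OCc1ccccc1 | intermediate
18 | 4-(benzyloxy)-3,5-dimethoxybenzyne (aryne carbons are the future C4a and C8a; OMe next to C8a) | COC1=C(OCc2ccccc2)C(OC)=CC#C1 | intermediate
19 | caesium alkoxide of the benzo-fused bicyclo[2.2.0]hexane formed by addition of the C8a aryl anion to C1, with the C1–C4 bond still intact and C2, C3 as in 10 | [Cs+].[O-]C12c3c(OC)c(OCc4ccccc4)c(OC)cc3C1(S(=O)(=O)c1ccccc1)[C@@H](COCc1ccccc1)[C@@H]2COCc1ccccc1 | intermediate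
20 | (2R,3R)-7-(benzyloxy)-2,3-bis[(benzyloxy)methyl]-6,8-dimethoxy-4-(phenylsulfonyl)-3,4-dihydronaphthalen-1(2H)-one, C4 epimers | O=C1c2c(cc(OC)c(OCc3ccccc3)c2OC)C(S(=O)(=O)c2ccccc2)[C@@H](COCc2ccccc2)[C@@H]1COCc1ccccc1 | intermediate
21 | (2R,3R)-7-(benzyloxy)-2,3-bis[(benzyloxy)methyl]-6,8-dimethoxy-4-(phenylsulfonyl)-1,2,3,4-tetrahydronaphthalen-1-ol, C1 and C4 epimers | OC1c2c(cc(OC)c(OCc3ccccc3)c2OC)C(S(=O)(=O)c2ccccc2)[C@@H](COCc2ccccc2)[C@@H]1COCc1ccccc1 | intermediate
22 | (2R,3R)-7-(benzyloxy)-2,3-bis[(benzyloxy)methyl]-6,8-dimethoxy-1,2,3,4-tetrahydronaphthalen-1-ol, C1 epimers | OC1c2c(cc(OC)c(OCc3ccccc3)c2OC)C[C@@H](COCc2ccccc2)[C@@H]1COCc1ccccc1 | intermediate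
23 | guaiacol (2-methoxyphenol) | COc1ccccc1O | starting material
24 | C1 benzylic cation of 22 | [CH+]1c2c(cc(OC)c(OCc3ccccc3)c2OC)C[C@@H](COCc2ccccc2)[C@@H]1COCc1ccccc1 | intermediate
25 | (1S,2R,3R)-7-(benzyloxy)-2,3-bis[(benzyloxy)methyl]-1-(4-hydroxy-3-methoxyphenyl)-6,8-dimethoxy-1,2,3,4-tetrahydronaphthalene | COc1cc([C@H]2c3c(cc(OC)c(OCc4ccccc4)c3OC)C[C@@H](COCc3ccccc3)[C@@H]2COCc2ccccc2)ccc1O | intermediate
26 | (+)-8-methoxyisolariciresinol, (1S,2R,3R) | COc1cc([C@H]2c3c(cc(OC)c(O)c3OC)C[C@@H](CO)[C@@H]2CO)ccc1O | target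

**Step count**

Total: 15 steps. Longest linear sequence: 12 steps (steps 1–7 and 11–15); the aryne precursor arm is 3 steps (8–10).

**Steps most likely to fail**

1. Step 11 (proposed new method). After the enolate has added to the aryne, the aryl anion may be protonated before it reaches the carbonyl, which would give plain α-arylation. The enolate may also add through oxygen, or the strained keto sulfone may be opened by fluoride or traces of water before the aryne forms. Base-mediated loss of benzyl alcohol from C2 of the product is a further possible loss.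
Fallback, known chemistry only: it sets out from aldehyde 11 and returns at the target 26. Stobbe condensation of 11 with dimethyl succinate (KOtBu, tBuOH) gives (E)-4-[4-(benzyloxy)-3,5-dimethoxyphenyl]-3-(methoxycarbonyl)but-3-enoic acid F1. Rhodium-catalysed asymmetric hydrogenation with a chiral bisphosphine, the ligand enantiomer chosen to give the R acid, gives (R)-4-[4-(benzyloxy)-3,5-dimethoxyphenyl]-3-(methoxycarbonyl)butanoic acid F2. Reduction of the ester group of its carboxylate salt with Ca(BH4)2 in EtOH and acid work-up give (R)-4-[4-(benzyloxy)-3,5-dimethoxybenzyl]dihydrofuran-2(3H)-one F3. Aldol addition of its lithium enolate (LDA, THF, −78 °C) to 4-(benzyloxy)-3-methoxybenzaldehyde, anti to the benzyl group, gives the trans α-(hydroxybenzyl)-β-benzyl lactone F4. TFA in CH2Cl2 then closes the tetralin ring by intramolecular Friedel–Crafts alkylation to the trans,trans aryltetralin lactone F5. LiAlH4 gives the 7,4'-di-O-benzyl ether of the target F6, and hydrogenolysis over Pd/C gives 26.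

2. Step 14. The cation may be attacked by guaiacol at the position para to the methoxy group or ortho to the hydroxyl, or from the face of C1 next to the C2 substituent. It may also lose a proton from C2, which would scramble that centre on re-protonation, or alkylate C5 of a second tetralin.
Fallback: it sets out from 22 and returns at 26. The nucleophile is changed to 2-bromo-6-methoxyphenol, in which bromine blocks the position ortho to the hydroxyl and hinders the position para to the methoxy group, so that only the position para to the hydroxyl is open. Alkylation under the same Lewis acid should give (1S,2R,3R)-7-(benzyloxy)-2,3-bis[(benzyloxy)methyl]-1-(3-bromo-4-hydroxy-5-methoxyphenyl)-6,8-dimethoxy-1,2,3,4-tetrahydronaphthalene F7. The blocking bromine is then removed together with the three benzyl groups in one hydrogenolysis (H2, Pd/C, Et3N, MeOH–EtOAc) to give 26.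

3. Step 6. The free lithium enolate may form toward C2 and expel benzyloxide, may add to unreacted cyclobutanone in an aldol self-condensation, or may be sulfenylated twice.
Fallback: it sets out from 8 and returns at 9. The enolate is trapped as it forms by adding LiHMDS to a mixture of 8 and Me3SiCl at −78 °C, which gives {[(3R,4R)-3,4-bis[(benzyloxy)methyl]cyclobut-1-en-1-yl]oxy}trimethylsilane F8. This neutral silyl enol ether is then sulfenylated with benzenesulfenyl chloride in CH2Cl2 at −78 °C to give 9.

**Further compounds**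

F1 | step 11 | (E)-4-[4-(benzyloxy)-3,5-dimethoxyphenyl]-3-(methoxycarbonyl)but-3-enoic acid | OC(=O)C/C(C(=O)OC)=C\c1cc(OC)c(OCc2ccccc2)c(OC)c1
F2 | step 11 | (R)-4-[4-(benzyloxy)-3,5-dimethoxyphenyl]-3-(methoxycarbonyl)butanoic acid | OC(=O)C[C@@H](Cc1cc(OC)c(OCc2ccccc2)c(OC)c1)C(=O)OC
F3 | step 11 | (R)-4-[4-(benzyloxy)-3,5-dimethoxybenzyl]dihydrofuran-2(3H)-one | O=C1C[C@@H](Cc2cc(OC)c(OCc3ccccc3)c(OC)c2)CO1
F4 | step 11 | (3S,4R)-4-[4-(benzyloxy)-3,5-dimethoxybenzyl]-3-{[4-(benzyloxy)-3-methoxyphenyl](hydroxy)methyl}dihydrofuran-2(3H)-one, ring substituents trans, carbinol epimers | O=C1[C@H](C(O)c2ccc(OCc3ccccc3)c(OC)c2)[C@@H](Cc2cc(OC)c(OCc3ccccc3)c(OC)c2)CO1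
F5 | step 11 | 7-(benzyloxy)-1-[4-(benzyloxy)-3-methoxyphenyl]-6,8-dimethoxytetralin with a γ-lactone fused at C2–C3 (carbonyl on C2), configured at C1, C2 and C3 as in the target | COc1cc([C@H]2c3c(cc(OC)c(OCc4ccccc4)c3OC)C[C@H]3COC(=O)[C@H]23)ccc1OCc1ccccc1
F6 | step 11 | 7,4'-di-O-benzyl-8-methoxyisolariciresinol, (1S,2R,3R) | COc1cc([C@H]2c3c(cc(OC)c(OCc4ccccc4)c3OC)C[C@@H](CO)[C@@H]2CO)ccc1OCc1ccccc1
F7 | step 14 | (1S,2R,3R)-7-(benzyloxy)-2,3-bis[(benzyloxy)methyl]-1-(3-bromo-4-hydroxy-5-methoxyphenyl)-6,8-dimethoxy-1,2,3,4-tetrahydronaphthalene | COc1cc([C@H]2c3c(cc(OC)c(OCc4ccccc4)c3OC)C[C@@H](COCc3ccccc3)[C@@H]2COCc2ccccc2)cc(Br)c1O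
F8 | step 6 | {[(3R,4R)-3,4-bis[(benzyloxy)methyl]cyclobut-1-en-1-yl]oxy}trimethylsilane | C[Si](C)(C)OC1=C[C@@H](COCc2ccccc2)[C@@H]1COCc1ccccc1
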